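The oxolane (O1; C2 with the 3,4-dimethoxyphenyl group; C3 and C4 with methyls; C5 with the 3,4,5-trimethoxyphenyl group) is opened at O1–C5 and redrawn as a cyclopropane with a C3–C5 bond. The route exploits C5: as a benzylic carbon it can leave a three-membered ring as a stabilised cation, while the oxygen of an aryl ketone at C2 returns as O1. One Lewis acid step thus cleaves C3–C5, forms O1–C5, closes the ring and sets C5 trans to the C4 methyl. The precursor is a 3,4-dimethoxyphenyl 1,2-dimethyl-3-(3,4,5-trimethoxyphenyl)cyclopropyl ketone in which only the methyl-bearing CH (future C4) needs a defined configuration; a closing ionic hydrogenation sets C3 and C2.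

Key step: step 6

Labels O1, C2, C3, C4, C5 are those of the oxolane of the target and are also used for the corresponding atoms of earlier compounds; cyclopropane and chain locants are marked as such.

Assumption: the benzylide of the (1R,4R,5R)-sulfide is taken to add to the Si face of the β-carbon of enone 5 (giving 2R in 12); if the sense is the opposite, the (1S,4S,5S)-sulfide is used and nothing else changes.

Step 1
Reactants: 1 tigloyl chloride [(2E)-2-methylbut-2-enoyl chloride]
Product: 2 (2E)-N-methoxy-N,2-dimethylbut-2-enamide
Conditions: MeNH(OMe)·HCl, K2CO3, CH2Cl2/H2O, 0 °C to rt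
Reagents that add atoms: N,O-dimethylhydroxylamine hydrochloride, CNOC.Cl
Why: Schotten–Baumann N-acylation of the hydroxylamine by the acid chloride is fast at 0 °C and leaves the E alkene untouched; no stereocentre is formed.

Step 2
Reactants: 2 (2E)-N-methoxy-N,2-dimethylbut-2-enamide; 3 3,4-dimethoxyphenylmagnesium bromide
Product: 5 (2E)-1-(3,4-dimethoxyphenyl)-2-methylbut-2-en-1-one, via magnesium chelate 4 (not isolated)
Conditions: THF, 0 °C; then 1 M HCl
Reagents that add atoms: none
Why: Weinreb ketone synthesis: the aryl Grignard reagent adds once and the N-methoxy chelate 4 holds until the acidic quench, so neither over-addition nor conjugate addition can occur; the acyl position on the arene is fixed by the reagent and no Lewis acid touches the enone or the methyl ethers.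

Step 3
Reactants: 6 (3,4,5-trimethoxyphenyl)methanol
Product: 7 5-(bromomethyl)-1,2,3-trimethoxybenzene
Conditions: PBr3, CH2Cl2, 0 °C
Reagents that add atoms: phosphorus tribromide, BrP(Br)Br
Why: Bromination of a primary benzylic alcohol with PBr3 (bromide displaces the phosphite ester in an SN2 step) is standard for electron-rich benzyl alcohols and leaves the ring and the methyl ethers alone at 0 °C; no stereocentre is involved.

Step 4
Reactants: 7 5-(bromomethyl)-1,2,3-trimethoxybenzene; 8 (1R,4R,5R)-isothiocineole
Product: 9 (1R,4R,5R,6R)-4,7,7-trimethyl-6-[(3,4,5-trimethoxyphenyl)methyl]-6-thiabicyclo[3.2.1]octan-6-ium tetrafluoroborate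
Conditions: NaBF4, CH2Cl2/H2O, rt
Reagents that add atoms: sodium tetrafluoroborate, [Na+].F[B-](F)(F)F
Why: SN2 S-alkylation of the thioether by the reactive benzylic bromide, with exchange to the non-nucleophilic tetrafluoroborate in the two-phase mixture so that bromide cannot reverse it; sulfur reacts through its less hindered exo lone pair, so a single configuration (6R) at sulfur should result.

Step 5
Reactants: 9 sulfonium tetrafluoroborate; 5 (2E)-1-(3,4-dimethoxyphenyl)-2-methylbut-2-en-1-one
Product: 12 (3,4-dimethoxyphenyl)[(1S,2R,3S)-1,2-dimethyl-3-(3,4,5-trimethoxyphenyl)cyclopropyl]methanone (methyls cis; aryl trans to both methyls), via benzylide 10 (not isolated), via betaine 11 (not isolated)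
Conditions: KN(SiMe3)2, THF, −78 °C; then 5, −78 °C to rt; chromatography
Reagents that add atoms: none
Why: Corey–Chaykovsky-type cyclopropanation (Michael-initiated ring closure) of an enone with a semi-stabilised chiral sulfonium benzylide: the bicyclic sulfide leaves one face of the ylide carbon open, conjugate addition to the β-carbon of 5 with the aryl ring kept away from the β-methyl gives betaine 11 and so ties the β-carbon (cyclopropane C2 of 12, R) to the ylide carbon, and the enolate then displaces the sulfide in a 3-exo-tet closure with inversion at the benzylic carbon and the aroyl group trans to the C2 methyl; the epimer with the aryl cis to the C2 methyl, which under reagent control carries the opposite C2, is removed by chromatography, while cyclopropane C1 and C3 are erased in step 6.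

Step 6
Reactants: 12 (3,4-dimethoxyphenyl)[(1S,2R,3S)-1,2-dimethyl-3-(3,4,5-trimethoxyphenyl)cyclopropyl]methanone
Product: 14 (2S,3S)-5-(3,4-dimethoxyphenyl)-3,4-dimethyl-2-(3,4,5-trimethoxyphenyl)-2,3-dihydrofuran (C4 methyl and C5 aryl trans), via ring-opened zwitterion 13 (not isolated)
Conditions: Sc(OTf)3 (10 mol%), 4 Å molecular sieves, CH2Cl2, 0 °C; Et3N quench
Reagents that add atoms: none
Why: Sc(OTf)3 binds the ketone oxygen of 12 and the cyclopropane bond between the acyl-bearing quaternary carbon (C3) and the benzylic carbon (C5) ionises, because only this bond joins the acceptor carbon to the donor carbon, giving scandium enolate–benzylic cation 13. The closest known reaction type is the Lewis acid-promoted Cloke–Wilson rearrangement of donor–acceptor cyclopropyl ketones to 2,3-dihydrofurans. The ring closes when the enolate oxygen, cis to C4 on the C2=C3 bond, adds to the trigonal cationic C5 in a 5-exo-trig closure (enolendo through oxygen), forming O1–C5. The new C5 stereocentre is controlled by the untouched C4 methyl: oxygen takes the cation face that places the trimethoxyphenyl ring trans to that methyl, and because the benzylic C5–O bond can re-ionise under the catalyst the trans isomer is also the equilibrium outcome. The step needs capture through oxygen and no loss of the C4 proton: return through carbon only rebuilds the strained cyclopropane, six-membered Friedel–Crafts closure onto the dimethoxyphenyl ring is slowed because that ring carries the metal-bound carbonyl, and a catalytic aprotic Lewis acid at 0 °C with an early Et3N quench keeps proton loss and later re-ionisation of 14 in check.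

Step 7
Reactants: 14 (2S,3S)-5-(3,4-dimethoxyphenyl)-3,4-dimethyl-2-(3,4,5-trimethoxyphenyl)-2,3-dihydrofuran
Product: 16 ligraminol A [(2S,3R,4S,5S)-2-(3,4-dimethoxyphenyl)-3,4-dimethyl-5-(3,4,5-trimethoxyphenyl)oxolane], via oxocarbenium ion 15 (not isolated)
Conditions: Et3SiH, CF3CO2H, CH2Cl2, −78 to −40 °C; Et3N quench
Reagents that add atoms: none
Why: Ionic hydrogenation of an enol ether: CF3CO2H protonates C3 on the face opposite the neighbouring C4 methyl to give the aryl-stabilised oxocarbenium ion 15 (C3 methyl cis to C4 methyl, 3R), and Et3SiH, present in excess from the start so that capture outruns re-deprotonation, delivers hydride to C2 on the face opposite both methyls, which sets 2S with the dimethoxyphenyl ring cis to the C3 methyl.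

Compound list
1 | tigloyl chloride, (2E)-2-methylbut-2-enoyl chloride | C/C=C(\C)C(Cl)=O | starting material
2 | (2E)-N-methoxy-N,2-dimethylbut-2-enamide | C/C=C(\C)C(=O)N(C)OC | intermediate
3 | 3,4-dimethoxyphenylmagnesium bromide (THF solution) | COc1ccc([Mg]Br)cc1OC | starting material
4 | bromomagnesium salt of the tetrahedral N-methoxy-N-methyl adduct of 2 and 3 (not isolated; both configurations at the new carbon, which is lost on collapse) | C/C=C(\C)C(O[Mg]Br)(N(C)OC)c1ccc(OC)c(OC)c1 | intermediate
5 | (2E)-1-(3,4-dimethoxyphenyl)-2-methylbut-2-en-1-one | C/C=C(\C)C(=O)c1ccc(OC)c(OC)c1 | intermediate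
6 | (3,4,5-trimethoxyphenyl)methanol | COc1cc(CO)cc(OC)c1OC | starting material
7 | 5-(bromomethyl)-1,2,3-trimethoxybenzene | COc1cc(CBr)cc(OC)c1OC | intermediate
8 | (1R,4R,5R)-4,7,7-trimethyl-6-thiabicyclo[3.2.1]octane (isothiocineole) | C[C@@H]1CC[C@@H]2C[C@H]1SC2(C)C | starting material
9 | (1R,4R,5R,6R)-4,7,7-trimethyl-6-[(3,4,5-trimethoxyphenyl)methyl]-6-thiabicyclo[3.2.1]octan-6-ium tetrafluoroborate | C[C@@H]1CC[C@@H]2C[C@H]1[S@@+](Cc1cc(OC)c(OC)c(OC)c1)C2(C)C.F[B-](F)(F)F | intermediate
10 | sulfonium benzylide from 9, carbanion on the benzylic carbon (not isolated) | C[C@@H]1CC[C@@H]2C[C@H]1[S@@+]([CH-]c1cc(OC)c(OC)c(OC)c1)C2(C)C | intermediate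
11 | betaine: sulfonium enolate formed by bonding the ylide carbon to the β-carbon of 5 (not isolated; enolate geometry open) | C[C@@H]1CC[C@@H]2C[C@H]1[S@@+]([C@@H](c1cc(OC)c(OC)c(OC)c1)[C@@H](C)C(C)=C([O-])c1ccc(OC)c(OC)c1)C2(C)C | intermediate
12 | (3,4-dimethoxyphenyl)[(1S,2R,3S)-1,2-dimethyl-3-(3,4,5-trimethoxyphenyl)cyclopropyl]methanone; methyls cis, aryl trans to both methyls | C[C@]1(C(=O)c2ccc(OC)c(OC)c2)[C@H](C)[C@H]1c3cc(OC)c(OC)c(OC)c3 | intermediate
13 | ring-opened zwitterion: enolate oxygen cis to C4, benzylic cation at C5, scandium on oxygen not drawn (not isolated) | [O-]/C(c1ccc(OC)c(OC)c1)=C(/C)[C@H](C)[CH+]c1cc(OC)c(OC)c(OC)c1 | intermediate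
14 | (2S,3S)-5-(3,4-dimethoxyphenyl)-3,4-dimethyl-2-(3,4,5-trimethoxyphenyl)-2,3-dihydrofuran | O1C(c2ccc(OC)c(OC)c2)=C(C)[C@H](C)[C@H]1c3cc(OC)c(OC)c(OC)c3 | intermediate
15 | (3R,4S,5S)-2-(3,4-dimethoxyphenyl)-3,4-dimethyl-5-(3,4,5-trimethoxyphenyl)-4,5-dihydro-3H-furan-1-ium trifluoroacetate (not isolated) | COc1ccc(C2=[O+][C@H](c3cc(OC)c(OC)c(OC)c3)[C@@H](C)[C@H]2C)cc1OC.[O-]C(=O)C(F)(F)F | intermediate
16 | ligraminol A, (2S,3R,4S,5S)-2-(3,4-dimethoxyphenyl)-3,4-dimethyl-5-(3,4,5-trimethoxyphenyl)oxolane | COc1ccc([C@H]2O[C@H](c3cc(OC)c(OC)c(OC)c3)[C@@H](C)[C@H]2C)cc1OC | target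

Total step count: 7. Longest linear sequence: 5 steps (steps 1, 2, 5, 6, 7; the branch through steps 3 and 4 is equally long).

Steps most likely to fail

Step 6. Ionisation may be slow, since the flanked 4-methoxy group of the trimethoxyphenyl ring is only a modest donor. Once formed, the cation may also leave by an exit other than return to oxygen: Friedel–Crafts closure onto the dimethoxyphenyl ring, or loss of the C4 proton, which would also erase the one stereocentre carried through. The fallback sets out from 12 and comes back at 14, and replaces the intramolecular ion-pair return by solvolysis. Acid-mediated opening of the donor–acceptor cyclopropane with water as an external nucleophile (TsOH·H2O, aqueous dioxane, warm) should give (3S)-1-(3,4-dimethoxyphenyl)-4-hydroxy-2,3-dimethyl-4-(3,4,5-trimethoxyphenyl)butan-1-one F1. This stands in equilibrium with its cyclic hemiketal, (4S)-2-(3,4-dimethoxyphenyl)-3,4-dimethyl-5-(3,4,5-trimethoxyphenyl)oxolan-2-ol F2. Cyclodehydration (pyridinium p-toluenesulfonate, toluene, 4 Å molecular sieves, 60 °C) then gives 14, and C5 should settle trans to the C4 methyl as the benzylic C–O bond equilibrates under the acid.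

Step 5. Transfer of chirality from the ylide carbon to the enone β-carbon may be incomplete because both modes of approach compete, the sense of induction is assumed, and conjugate addition to a trisubstituted enone may be slow enough for the ylide to decay. The fallback sets out from 7 and comes back at 12, and replaces reagent control by resolution. Bromide 7 with tetrahydrothiophene and NaBF4 (CH2Cl2/H2O) should give 1-[(3,4,5-trimethoxyphenyl)methyl]thiolan-1-ium tetrafluoroborate F3. Its benzylide (KN(SiMe3)2, THF, −78 °C to rt) should cyclopropanate 5 to the racemic ketone with aryl trans to both methyls, that is 12 together with its enantiomer, (3,4-dimethoxyphenyl)[(1R,2S,3R)-1,2-dimethyl-3-(3,4,5-trimethoxyphenyl)cyclopropyl]methanone F4. Preparative chromatography on a chiral stationary phase then separates 12 from F4.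

Step 7. The oxocarbenium ion may equilibrate through the enol ether before hydride capture, which would turn C3 to the more stable arrangement trans to the C4 methyl; protonation may also be poorly face-selective, and the acid may ionise the two benzylic ether bonds. The fallback sets out from 14 and comes back at 16, and avoids any cation. Heterogeneous hydrogenation (H2, Rh/Al2O3, EtOAc, a trace of Et3N, rt) should deliver both hydrogens syn from the metal surface to the face opposite the allylic C4 methyl, setting C2 and C3 in one event; no further compound arises (F0).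

Further compounds
F1 | step 6 | (3S)-1-(3,4-dimethoxyphenyl)-4-hydroxy-2,3-dimethyl-4-(3,4,5-trimethoxyphenyl)butan-1-one (chain locants; mixture at C2 and C4) | COc1ccc(C(=O)C(C)[C@H](C)C(O)c2cc(OC)c(OC)c(OC)c2)cc1OC
F2 | step 6 | (4S)-2-(3,4-dimethoxyphenyl)-3,4-dimethyl-5-(3,4,5-trimethoxyphenyl)oxolan-2-ol (mixture at C2, C3 and C5) | COc1ccc(C2(O)OC(c3cc(OC)c(OC)c(OC)c3)[C@@H](C)C2C)cc1OC
F3 | step 5 | 1-[(3,4,5-trimethoxyphenyl)methyl]thiolan-1-ium tetrafluoroborate | COc1cc(C[S+]2CCCC2)cc(OC)c1OC.F[B-](F)(F)F
F4 | step 5 | (3,4-dimethoxyphenyl)[(1R,2S,3R)-1,2-dimethyl-3-(3,4,5-trimethoxyphenyl)cyclopropyl]methanone | C[C@@]1(C(=O)c2ccc(OC)c(OC)c2)[C@@H](C)[C@@H]1c3cc(OC)c(OC)c(OC)c3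
F0 | step 7 | none | none
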